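The flask was a stirred, isothermal vessel holding 8.4 mM initiator, 3.8 mM impurity and 0.420 M transfer agent, into which 1.4 M of free monomer was fed over 6.0 min.

all flasks: free monomer 1.4 M (fed, over 6.0 min); initiator 8.4 mM; impurity 3.8 mM
- Thursday's: transfer agent 0.21 M; run made earlier; the fed solution adds 0.20 times the starting volume
- Sunday's: transfer agent 0.84 M; run made earlier; the fed solution adds 0.20 times the starting volume
- flask: transfer agent 0.420 M; the fed solution adds 0.20 times the starting volume; time 50 min

- Thursday's (time / min: monomer in chains / %, free monomer / %): 15.0: 3, 97; 30.0: 4, 97; 50.0: 8, 91; 60.0: 11, 92
- Sunday's (time / min: monomer in chains / %, free monomer / %): 5.00: 0, 82; 12.0: 1, 96; 25.0: 5, 98; 60.0: 8, 94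

(scatter of a reading: 1.5 percentage points)

- amounts are per litre of the starting volume; all of the dose is in the solution fed
- the average divides the monomer in chains by the number of chains begun, living and dead together
- what may be going on: free monomer + initiator -> living end + monomer in chains; free monomer + living end -> monomer in chains + living end; living end + transfer agent -> dead chain; free monomer + initiator -> spent initiator A; living end -> dead end B; initiator + impurity -> spent initiator C
- the earlier runs do not show the number of chains; that part of a forecast is a guess
- percentages count the whole charge, also what has not yet gone in

1. whether the average number of monomer units in a chain (chains begun, living or dead) reaches 10 by 50 min (yes / no)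
2. average number of monomer units in a chain (chains begun, living or dead) at 50 min

I turned the question round: what had to be true for the average to stay under 10 at 50 min? In the proposed steps each chain begun takes one initiator, and the transfer step ends a chain without beginning another, so chains begun could not exceed the initiator charge. A short average therefore needed monomer in chains below 6.00% of the charge.

The flask's transfer agent lay between Thursday's and Sunday's, and at 60.0 min those runs read 11% and 8% monomer in chains. Thursday's reading at 50.0 min was 8%, which is 2 percentage points above that threshold, against a scatter of 1.5 points. That reading gave 13.3 for the floor length F, monomer in chains divided by initiator charged, the least the average can be. If the impurity took its whole charge of initiator, one for one, chains begun stopped at 4.60 mM, and the threshold fell to 3.29%. With F above 10, I committed to yes, and expected the average to lie above F.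

The forecast answered yes, with an average of 30, and warned: “Chains begun cannot be read from the runs”.

The flask gave yes, with an average of 35.9.

    free monomer + initiator → living end + monomer in chains (k = 0.0410 M⁻¹ min⁻¹)
    free monomer + living end → monomer in chains + living end, rate k2*[living end]*[free monomer] (k = 1.50 M⁻¹ min⁻¹)
    living end + transfer agent → dead chain (kL = 0.0250 M⁻¹ min⁻¹)
    free monomer + initiator → spent initiator A (k = 0.0210 M⁻¹ min⁻¹)
    living end → dead end B (k = 0.0230 min⁻¹)
    initiator + impurity → spent initiator C (k = 53.0 M⁻¹ min⁻¹)

The flask held 7.71% monomer in chains at 50.0 min, so its F was 12.8, lower than the average, which had passed 10 at 12.8 min. At that same 50.0 min, free monomer went onto living ends 270 times as fast as into starting chains, with 1.65% of the initiator left. Half of the growth up to 50 min was done by 26.1 min. Sunday's run, a second flask, read 5% at 25.0 min, an F of 8.33, and 8% at 60.0 min, an F of 13.3.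

Readings and results stem from a simulated flask with constants of no real substance, and the scatter is random.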